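## Structural features

Compound 21 is an isoflavone. Benzene ring A is fused along C4a–C8a to the 4-pyranone ring C, and the 2,4-dihydroxyphenyl ring B is attached to C3 by one aryl–vinyl bond. Ring A carries a different group on every remaining carbon: OMe at C5 (peri to the C4 carbonyl), a 3-methylbut-2-enyl (prenyl) chain at C6, a free hydroxyl at C7 and hydrogen at C8. There is no stereocentre, and the side-chain alkene bears two identical methyl groups, so no neighbouring stereocentres have to be related. The fragile parts are the electron-rich trisubstituted alkene (acid can cyclise it onto the C7 hydroxyl to a dimethylchroman; it rules out hydrogenolysis and electrophilic halogen), the three phenols (competing nucleophiles, easily oxidised) and C2 of the pyranone, which hard nucleophiles attack with ring opening. The real difficulty is regiochemical: the three oxygens of the phloroglucinol-type ring A must be told apart (methyl on O5, hydrogen on O7, O1 in the ring) and the prenyl group must sit at C6, not C8. The key step exploits that C4a and C8a are neighbours carrying the C4 acyl carbon and O1, with the C5 methoxy group beside C4a. A C4a≡C8a aryne polarised by that methoxy group can take an oxygen nucleophile at C8a and hand the resulting carbanion at C4a to an acyl group.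

## Logic of the disconnections

**21 ⇒ 20 ⇒ 19.** Only protecting-group bonds are cut: the O7–Si bond (from 20) and the two acetal O–CH2 bonds on ring B (from 19). Every phenol must be masked while an aryne is present, and a bulky silyl group on O7 neither directs lithiation nor needs acid beside the prenyl group for its removal. No skeleton is simplified; the gain is a ring-forming step run on a molecule without acidic OH. The forward demand is one of order: the acetals go first, while O7 is still silylated so that no phenol flanks the alkene in acid, and fluoride comes last.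

**19 ⇒ 11 + 16.** The bonds O1–C8a and C4–C4a are cut, which opens ring C. This separates ring A from a C2–C3–C4 unit that already carries ring B. The atom mapping, the ring substitution pattern and the (Z)-geometry of 16 were checked and are mutually consistent, so the two partners are used without structural change. The gain is two fragments of similar size and a ring A with no carbonyl group. The forward step must add oxygen at C8a and carbon at C4a, arylate the enolate on oxygen and not carbon, close the ring before the aryl anion is protonated, and spare the silyl ether.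

**11 ⇒ 9 (through 10).** The S–O bond of the sulfonate is cut and the oxygen is returned to a carbamate. The carbamate is what allows silicon to be placed on the neighbouring carbon, and it is a stable, storable precursor. The forward demand is removal of the carbamoyl group without touching either silyl group. An N–H carbamate is therefore chosen, which an amine base expels as the isocyanate so that the phenoxide can be sulfonylated in the same flask.

**9 ⇒ 5.** The C–Si bond at the ring carbon between the carbamate oxygen and OMe is cut. That carbon is the only free position flanked by two coordinating oxygens; the other free position lies beside the bulky, non-coordinating silyl ether. The gain is removal of the last substituent that needs C–H functionalisation. The forward lithiation must be ortho-directed and faster than deprotonation of the benzylic–allylic CH2 of the prenyl group.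

**5 ⇒ 4 ⇒ 3.** The O–Si bond and the O–C(O)N bond are cut. The two hydroxyls of 3 differ sterically: one is flanked by the prenyl chain, the other by two hydrogens. The gain is a diol in which the methyl ether is already in place, so no selective methylation is needed anywhere in the route. The forward carbamoylation must choose the unhindered hydroxyl.

**3 ⇒ 1 + 2.** The bond between the ring and the prenyl CH2 is cut. Both pieces are commercial, and 1 already has one of its three oxygens methylated. The forward step must alkylate on carbon and not oxygen, once only, and at a position between OH and OMe rather than between the two OH groups.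

**16 ⇒ 14 ⇒ 13 ⇒ 12.** The C2–C3 bond (formyl carbon to the α-carbon) is cut, then the two acetal O–C bonds, then the ester O–CH3 bond. The α-carbon of an arylacetate is the natural nucleophile for a one-carbon electrophile, and the ester becomes C4. The gain is a commercial acid. The forward demands are base-stable phenol protection and a mild acidic work-up that liberates the enol without cleaving the acetals.

## Other disconnections considered

**Alternative 1:** Three bonds of ring C are cut (C3–C4, O1–C2, C2=C3). The pieces are the ring A benzodioxinone A1, the ring B phosphonium salt A2 and a formate donor.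
- Forward key step: the benzylidene ylide from A2 opens A1 by C-acylation with loss of acetone, the freed phenoxide is O-formylated, and the acyl ylide olefinates the formate carbonyl to give A3.
- In favour: each elementary event has precedent on simpler substrates. No fluoride is involved, so all three phenols can be MOM ethers and one acid step finishes the synthesis; on end-game length this alternative is better by one step. The ring A oxygens are distinguished by the carboxyl group (chelation), which is better than the steric bias relied on in steps 1 and 2.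
- Against: A1 is a pentasubstituted salicylate, so a carboxyl carbon must be installed in addition to everything 11 needs, and the C6-versus-C8 placement of the prenyl group is not made easier. Its carbonyl is flanked by OMe and the ring oxygen and is hindered toward a bulky ylide. Acylation consumes a second equivalent of ylide. The stabilised acyl ylide beside an ortho-substituted aryl ring is a weak nucleophile even toward a formate.
- Comparison: structurally both plans join ring A and ring B through ring C. Mechanistically this one needs three consecutive events in one flask, each outrunning loss of the labile formate, whereas the chosen plan needs one aryne capture with the right O/C selectivity. Step economy is about equal.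

**Alternative 2:** The C3–C4 bond is cut. The precursor is the keto aldehyde A4.
- Forward key step: a triazolium-derived carbene turns the aldehyde into an acyl-anion equivalent that adds to the tethered aryl ketone and gives racemic A5. Dehydration would then give A3.
- In favour: the step is catalytic, mild and fluoride-free. Intramolecular aldehyde–ketone benzoin closure to 3-hydroxychroman-4-ones is established chemistry; on mechanistic precedent this alternative is better than the chosen plan. An all-MOM protecting scheme is possible.
- Against: the aldehyde of A4 has two ortho oxygens and should form the carbene adduct slowly. The α-aryloxy ketone has an acidic CH2 that can condense onto the aldehyde under the base needed (Rap–Stoermer-type benzofuran formation). The stereocentre of A5 is created only to be destroyed, and the dehydration must avoid acid because of the MOM and prenyl groups. A4 needs the same oxygen differentiation on ring A plus a formylation and an O-alkylation.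
- Comparison: structurally less convergent in effect, since ring A must arrive as a fully substituted salicylaldehyde. The route would be two to three steps longer.

**Alternative 3:** Ring A is cut at C7–C8 and C5–C6. The pieces are the pyranone ester A6 and the N-methoxy-N-methylamide A7.
- Forward key step: the lateral carbanion of the 2-methyl group of A6 is acylated by A7, and the derived dianion closes onto the ester to give A8 after tautomerisation.
- In favour: the prenyl position is fixed by construction, because C6 is the α-carbon of A7. No C6/C8 ambiguity and no steric discrimination between hydroxyls arise; on regiochemical certainty of the carbon skeleton this alternative is better than the chosen plan. Rings B and C are secured early.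
- Against: A8 is a 5,7-diol, and the target needs methyl on the chelated, less reactive O5 and hydrogen on O7. This requires protection of O7, forced methylation of O5 and deprotection. The key step needs several equivalents of strong amide base on a 4-pyranone whose C2 is electrophilic, and the dianion can be acylated or protonated at the wrong site.
- Comparison: mechanistically this step is as unproven on its substrate class as the chosen one, so neither plan has an advantage there. The extra oxygen manipulations make the route equal or longer.

Key step: step 9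

Remark on the chemistry: ring atoms of all intermediates are referred to by the chromen-4-one numbering of 21; prenyl = 3-methylbut-2-en-1-yl, MOM = methoxymethyl, TIPS = triisopropylsilyl, TBS = tert-butyldimethylsilyl, TMS = trimethylsilyl.

## Route

Step 1
Reactants: 1 5-methoxybenzene-1,3-diol; 2 1-bromo-3-methylbut-2-ene (prenyl bromide)
Product: 3 5-methoxy-4-(3-methylbut-2-en-1-yl)benzene-1,3-diol
Conditions: 2 (0.8 equiv), KOH (1.0 equiv), H2O, 0 °C to rt
Reagents that add atoms: none
Why: C-alkylation of an ambident phenoxide in water, where hydrogen bonding to oxygen favours attack through carbon; the two equivalent positions between OH and OMe are each ortho to one oxygen and para to the other, so 3 should be the main mono-C-prenyl product and is separated from the symmetric 2-prenyl isomer by chromatography.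

Step 2
Reactants: 3 5-methoxy-4-(3-methylbut-2-en-1-yl)benzene-1,3-diol
Product: 4 3-hydroxy-5-methoxy-4-(3-methylbut-2-en-1-yl)phenyl N-isopropylcarbamate
Conditions: i-PrNCO (1.0 equiv), Et3N (0.1 equiv), CH2Cl2, −20 to 0 °C
Reagents that add atoms: isopropyl isocyanate, CC(C)N=C=O
Why: Base-catalysed addition of a phenol to an isocyanate; the hydroxyl para to the prenyl chain has two ortho hydrogens and should react ahead of the hydroxyl that is buttressed by the chain.

Step 3
Reactants: 4 3-hydroxy-5-methoxy-4-(3-methylbut-2-en-1-yl)phenyl N-isopropylcarbamate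
Product: 5 3-methoxy-4-(3-methylbut-2-en-1-yl)-5-(triisopropylsilyloxy)phenyl N-isopropylcarbamate
Conditions: TIPSCl (1.3 equiv), imidazole (2.5 equiv), DMF, rt
Reagents that add atoms: triisopropylsilyl chloride, CC(C)[Si](Cl)(C(C)C)C(C)C
Why: Standard silylation of the one remaining phenol; imidazole is too weak a base to eliminate the N–H carbamate.

Step 4
Reactants: 5 3-methoxy-4-(3-methylbut-2-en-1-yl)-5-(triisopropylsilyloxy)phenyl N-isopropylcarbamate
Product: 9 3-methoxy-4-(3-methylbut-2-en-1-yl)-5-(triisopropylsilyloxy)-2-(trimethylsilyl)phenyl N-isopropylcarbamate, via N-silyl carbamate 6 (not isolated), via aryllithium 7 (not isolated), via bis-silyl carbamate 8 (not isolated)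
Conditions: TBSOTf (1.1 equiv), TMEDA (1.1 equiv), Et2O, 0 °C to rt; then TMEDA (2 equiv), n-BuLi (2 equiv), −78 °C; then TMSCl (3 equiv), −78 °C to rt; aq NaHSO4 work-up
Reagents that add atoms: trimethylsilyl chloride, C[Si](C)(C)Cl; retained in intermediates 6 to 8 only: tert-butyldimethylsilyl triflate, CC(C)(C)[Si](C)(C)OS(=O)(=O)C(F)(F)F, and n-butyllithium, [Li]CCCC
Why: Directed ortho-metalation; in situ N-silylation turns the N–H carbamate into a tertiary carbamate director, the carbon between the carbamate oxygen and OMe is activated by both, the other ortho position is blocked by the non-coordinating TIPS ether, and the N–Si bond is hydrolysed on work-up.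

Step 5
Reactants: 9 3-methoxy-4-(3-methylbut-2-en-1-yl)-5-(triisopropylsilyloxy)-2-(trimethylsilyl)phenyl N-isopropylcarbamate
Product: 11 3-methoxy-4-(3-methylbut-2-en-1-yl)-5-(triisopropylsilyloxy)-2-(trimethylsilyl)phenyl trifluoromethanesulfonate, via silyl phenol 10 (not isolated)
Conditions: DBU (1.5 equiv), Et2NH (1.5 equiv), MeCN, 40 °C; then PhNTf2 (1.5 equiv), rt
Reagents that add atoms: N-phenylbis(trifluoromethanesulfonimide), FC(F)(F)S(=O)(=O)N(c1ccccc1)S(=O)(=O)C(F)(F)F
Why: E1cB cleavage of the N–H carbamate (the isocyanate is trapped by diethylamine as a urea) followed by sulfonylation of the phenoxide with a mild triflating agent; neither silyl group nor the alkene is affected by amine bases.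

Step 6
Reactants: 12 2-(2,4-dihydroxyphenyl)acetic acid
Product: 13 methyl 2-(2,4-dihydroxyphenyl)acetate
Conditions: MeOH, H2SO4 (cat.), reflux
Reagents that add atoms: methanol, CO
Why: Fischer esterification; in methanol any lactone formed with the ortho hydroxyl is reopened to the methyl ester.

Step 7
Reactants: 13 methyl 2-(2,4-dihydroxyphenyl)acetate
Product: 14 methyl 2-[2,4-bis(methoxymethoxy)phenyl]acetate
Conditions: MOMCl (3 equiv), i-Pr2NEt (4 equiv), CH2Cl2, 0 °C to rt
Reagents that add atoms: chloromethyl methyl ether, COCCl
Why: O-alkylation of both phenols as acetals with a weak amine base that does not trigger lactonisation onto the ester; MOM ethers tolerate the hydride base of step 8 and the fluoride of step 9.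

Step 8
Reactants: 14 methyl 2-[2,4-bis(methoxymethoxy)phenyl]acetate
Product: 16 methyl (Z)-2-[2,4-bis(methoxymethoxy)phenyl]-3-hydroxyacrylate, via sodium enolate 15 (not isolated)
Conditions: HCO2Me (8 equiv), NaH (2.5 equiv), THF, 0 °C to rt; then cold aq AcOH to pH 5
Reagents that add atoms: methyl formate, COC=O; retained in intermediate 15 only: sodium hydride, [Na+].[H-]
Why: Crossed Claisen condensation of an arylacetate with a non-enolisable formate, driven by formation of the stabilised enolate; mild acidification should give the hydrogen-bonded (Z)-enol (in equilibrium with its formyl tautomer) without acetal cleavage.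

Step 9
Reactants: 11 3-methoxy-4-(3-methylbut-2-en-1-yl)-5-(triisopropylsilyloxy)-2-(trimethylsilyl)phenyl trifluoromethanesulfonate; 16 methyl (Z)-2-[2,4-bis(methoxymethoxy)phenyl]-3-hydroxyacrylate
Product: 19 3-[2,4-bis(methoxymethoxy)phenyl]-5-methoxy-6-(3-methylbut-2-en-1-yl)-7-(triisopropylsilyloxy)-4H-chromen-4-one, via aryne 17 (not isolated), via aryl anion 18 (not isolated)
Conditions: 11 (1.3 equiv), 16 (1.0 equiv), CsF (3 equiv), THF, 65 °C
Reagents that add atoms: none
Why: Proposed new method: fluoride attacks the trimethylsilyl group of 11 and triflate leaves to give aryne 17, whose triple bond is polarised by the inductively withdrawing C5 methoxy group, so the enolate oxygen of 16 should add at C8a (remote from OMe, flanked only by C8–H) and place the carbanion at C4a beside OMe in 18. The chelated (Z)-enolate holds the ester carbonyl within reach of C4a, which attacks it in a 6-exo-trig acyl substitution and expels methoxide to close ring C; the methoxide is quenched by a further molecule of enol, so only the aryne-forming fluoride is consumed. The closest known reaction type is the fluoride-mediated annulation of arynes with salicylate esters to xanthones (O-arylation, then capture of the ester by the aryl anion); here the phenoxide is replaced by its vinylogue, a β-oxido acrylate. No stereocentre is formed. Three selectivities are needed: the orientation of addition, secured by the C5 methoxy group; O- over C-arylation, expected because the very reactive aryne is attacked at the site of highest charge and the α-carbon is shielded by the ortho-substituted aryl ring; and cyclisation before protonation of 18, favoured by the six-membered transition state and by THF as a poor proton donor. The TIPS ether should survive because fluoride attacks the ortho-activated aryl–SiMe3 bond much faster than the hindered Si–O bond and CsF is sparingly soluble in THF; the MOM ethers and the prenyl group are inert.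

Step 10
Reactants: 19 3-[2,4-bis(methoxymethoxy)phenyl]-5-methoxy-6-(3-methylbut-2-en-1-yl)-7-(triisopropylsilyloxy)-4H-chromen-4-one
Product: 20 3-(2,4-dihydroxyphenyl)-5-methoxy-6-(3-methylbut-2-en-1-yl)-7-(triisopropylsilyloxy)-4H-chromen-4-one
Conditions: 2 M HCl in MeOH/THF (1:1), 40 °C
Reagents that add atoms: none
Why: Acid-catalysed transacetalisation of the two MOM ethers to dimethoxymethane; the silyl ether of the electron-poor C7 oxygen is slow to cleave in acid, and while it is in place neither oxygen next to the prenyl chain is a free phenol, which removes the usual path to a dimethylchroman.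

Step 11
Reactants: 20 3-(2,4-dihydroxyphenyl)-5-methoxy-6-(3-methylbut-2-en-1-yl)-7-(triisopropylsilyloxy)-4H-chromen-4-one
Product: 21 7-hydroxy-3-(2,4-dihydroxyphenyl)-5-methoxy-6-(3-methylbut-2-en-1-yl)-4H-chromen-4-one
Conditions: Bu4NF (1.2 equiv), AcOH (1.2 equiv), THF, 0 °C
Reagents that add atoms: none
Why: Fluoride cleavage of an aryl silyl ether, especially easy here because the C7 phenoxide is conjugated with the C4 carbonyl; buffering with acetic acid keeps the medium from becoming basic enough to attack C2.

## Compound list

1 | 5-methoxybenzene-1,3-diol (5-methoxyresorcinol) | COc1cc(O)cc(O)c1 | starting material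
2 | 1-bromo-3-methylbut-2-ene (prenyl bromide) | CC(C)=CCBr | starting material
3 | 5-methoxy-4-(3-methylbut-2-en-1-yl)benzene-1,3-diol | COc1cc(O)cc(O)c1CC=C(C)C | intermediate
4 | 3-hydroxy-5-methoxy-4-(3-methylbut-2-en-1-yl)phenyl N-isopropylcarbamate | COc1cc(OC(=O)NC(C)C)cc(O)c1CC=C(C)C | intermediate
5 | 3-methoxy-4-(3-methylbut-2-en-1-yl)-5-(triisopropylsilyloxy)phenyl N-isopropylcarbamate | COc1cc(OC(=O)NC(C)C)cc(O[Si](C(C)C)(C(C)C)C(C)C)c1CC=C(C)C | intermediate
6 | 3-methoxy-4-(3-methylbut-2-en-1-yl)-5-(triisopropylsilyloxy)phenyl N-(tert-butyldimethylsilyl)-N-isopropylcarbamate | COc1cc(OC(=O)N(C(C)C)[Si](C)(C)C(C)(C)C)cc(O[Si](C(C)C)(C(C)C)C(C)C)c1CC=C(C)C | intermediate (not isolated)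
7 | 2-lithio derivative of 6 (lithium on the carbon between the carbamate oxygen and OMe) | COc1c([Li])c(OC(=O)N(C(C)C)[Si](C)(C)C(C)(C)C)cc(O[Si](C(C)C)(C(C)C)C(C)C)c1CC=C(C)C | intermediate (not isolated)
8 | 3-methoxy-4-(3-methylbut-2-en-1-yl)-5-(triisopropylsilyloxy)-2-(trimethylsilyl)phenyl N-(tert-butyldimethylsilyl)-N-isopropylcarbamate | COc1c([Si](C)(C)C)c(OC(=O)N(C(C)C)[Si](C)(C)C(C)(C)C)cc(O[Si](C(C)C)(C(C)C)C(C)C)c1CC=C(C)C | intermediate (not isolated)
9 | 3-methoxy-4-(3-methylbut-2-en-1-yl)-5-(triisopropylsilyloxy)-2-(trimethylsilyl)phenyl N-isopropylcarbamate | COc1c([Si](C)(C)C)c(OC(=O)NC(C)C)cc(O[Si](C(C)C)(C(C)C)C(C)C)c1CC=C(C)C | intermediate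
10 | 3-methoxy-4-(3-methylbut-2-en-1-yl)-5-(triisopropylsilyloxy)-2-(trimethylsilyl)phenol | COc1c([Si](C)(C)C)c(O)cc(O[Si](C(C)C)(C(C)C)C(C)C)c1CC=C(C)C | intermediate (not isolated)
11 | 3-methoxy-4-(3-methylbut-2-en-1-yl)-5-(triisopropylsilyloxy)-2-(trimethylsilyl)phenyl trifluoromethanesulfonate | COc1c([Si](C)(C)C)c(OS(=O)(=O)C(F)(F)F)cc(O[Si](C(C)C)(C(C)C)C(C)C)c1CC=C(C)C | intermediate
12 | 2-(2,4-dihydroxyphenyl)acetic acid | OC(=O)Cc1ccc(O)cc1O | starting material
13 | methyl 2-(2,4-dihydroxyphenyl)acetate | COC(=O)Cc1ccc(O)cc1O | intermediate
14 | methyl 2-[2,4-bis(methoxymethoxy)phenyl]acetate | COC(=O)Cc1ccc(OCOC)cc1OCOC | intermediate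
15 | sodium (Z)-2-[2,4-bis(methoxymethoxy)phenyl]-3-methoxy-3-oxoprop-1-en-1-olate | [Na+].[O-]/C=C(/c1ccc(OCOC)cc1OCOC)C(=O)OC | intermediate (not isolated)
16 | methyl (Z)-2-[2,4-bis(methoxymethoxy)phenyl]-3-hydroxyacrylate | O/C=C(/c1ccc(OCOC)cc1OCOC)C(=O)OC | intermediate
17 | 3-methoxy-4-(3-methylbut-2-en-1-yl)-5-(triisopropylsilyloxy)benzyne (1,2-didehydrobenzene; triple bond between the former triflate and silyl carbons) | COC1=C(CC=C(C)C)C(O[Si](C(C)C)(C(C)C)C(C)C)=CC#C1 | intermediate (not isolated)
18 | aryl carbanion of methyl (Z)-2-[2,4-bis(methoxymethoxy)phenyl]-3-[3-methoxy-4-(3-methylbut-2-en-1-yl)-5-(triisopropylsilyloxy)phenoxy]acrylate (charge on the ring carbon between the ether oxygen and OMe) | COC(=O)/C(=C\Oc1cc(O[Si](C(C)C)(C(C)C)C(C)C)c(CC=C(C)C)c(OC)[c-]1)c1ccc(OCOC)cc1OCOC | intermediate (not isolated)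
19 | 3-[2,4-bis(methoxymethoxy)phenyl]-5-methoxy-6-(3-methylbut-2-en-1-yl)-7-(triisopropylsilyloxy)-4H-chromen-4-one | COc1c(CC=C(C)C)c(O[Si](C(C)C)(C(C)C)C(C)C)cc2occ(-c3ccc(OCOC)cc3OCOC)c(=O)c12 | intermediate
20 | 3-(2,4-dihydroxyphenyl)-5-methoxy-6-(3-methylbut-2-en-1-yl)-7-(triisopropylsilyloxy)-4H-chromen-4-one | COc1c(CC=C(C)C)c(O[Si](C(C)C)(C(C)C)C(C)C)cc2occ(-c3ccc(O)cc3O)c(=O)c12 | intermediate
21 | 7-hydroxy-3-(2,4-dihydroxyphenyl)-5-methoxy-6-(3-methylbut-2-en-1-yl)-4H-chromen-4-one (CNP0121160.0) | COc1c(CC=C(C)C)c(O)cc2occ(-c3ccc(O)cc3O)c(=O)c12 | target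

## Step count and least certain steps

Total: 11 steps. Steps 1–5 make 11, steps 6–8 make 16, and steps 9–11 join them and finish. Longest linear sequence: 8 steps (1, 2, 3, 4, 5, 9, 10, 11).

**Step 9 (key step, proposed new method).** The most likely failures are:
- arylation of the ambident enolate on carbon, followed by insertion of the aryne into the C–CHO bond;
- protonation of the aryl anion by unreacted enol before ring closure;
- reaction through an enolate rotamer whose ester group cannot reach C4a;
- fluoride-induced loss of the silyl ether before annulation, which would set free a competing phenoxide.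

Fallback with known chemistry, setting out from 14 and 11 and returning at 19:
- Saponification of 14 (LiOH, THF/H2O) gives 2-[2,4-bis(methoxymethoxy)phenyl]acetic acid F1.
- The aryne from 11 is generated with CsF in THF in the presence of F1. This is the known insertion of arynes into the C–O bond of carboxylic acids: the carboxylate oxygen adds at C8a and the acyl group migrates to the C4a carbanion. It gives the 2-hydroxy deoxybenzoin 2-[2,4-bis(methoxymethoxy)phenyl]-1-[2-hydroxy-6-methoxy-5-(3-methylbut-2-en-1-yl)-4-(triisopropylsilyloxy)phenyl]ethan-1-one F2.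
- Condensation of F2 with N,N-dimethylformamide dimethyl acetal (toluene, 90 °C) supplies C2 and closes ring C to 19.

This path avoids the O/C ambiguity, because a carboxylate has only oxygen nucleophilic sites, at the price of one more step.

**Step 1.** Alkylation can occur at the carbon between the two hydroxyls, on oxygen, or twice, because every ring position of the phenoxide is activated. Fallback from 1, returning at 4 (it also bypasses step 2):
- Monosilylation of 1 (TIPSCl, imidazole, excess diol) gives 3-methoxy-5-(triisopropylsilyloxy)phenol F3.
- MOMCl/i-Pr2NEt gives triisopropyl[3-methoxy-5-(methoxymethoxy)phenoxy]silane F4.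
- Directed lithiation between the MOM ether and OMe (n-BuLi, THF, 0 °C), transmetalation with CuBr·SMe2 and alkylation with 2 give triisopropyl[3-methoxy-5-(methoxymethoxy)-4-(3-methylbut-2-en-1-yl)phenoxy]silane F5.
- Bu4NF frees the hydroxyl para to the prenyl chain, giving 3-methoxy-5-(methoxymethoxy)-4-(3-methylbut-2-en-1-yl)phenol F6.
- i-PrNCO/Et3N gives 3-methoxy-5-(methoxymethoxy)-4-(3-methylbut-2-en-1-yl)phenyl N-isopropylcarbamate F7.
- Dilute HCl in MeOH at rt removes the MOM group and gives 4.

**Step 2.** Carbamoylation may occur at the hindered hydroxyl or at both, because an isocyanate is a small electrophile. Fallback from 3, returning at 5: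
- TBSCl (1.0 equiv), imidazole, CH2Cl2, −20 °C silylates the unhindered hydroxyl selectively and gives 5-(tert-butyldimethylsilyloxy)-3-methoxy-2-(3-methylbut-2-en-1-yl)phenol F8.
- TIPSOTf/2,6-lutidine gives tert-butyl[3-methoxy-4-(3-methylbut-2-en-1-yl)-5-(triisopropylsilyloxy)phenoxy]dimethylsilane F9.
- KHF2 in MeOH at rt removes the smaller, unhindered aryl silyl ether first and gives 3-methoxy-4-(3-methylbut-2-en-1-yl)-5-(triisopropylsilyloxy)phenol F10.
- i-PrNCO/Et3N converts F10 into 5.

**Step 4.** Incomplete N-silylation would lead to base-induced loss of the carbamate as isocyanate, and the butyllithium could deprotonate the benzylic–allylic CH2 of the prenyl chain instead of the ring. Fallback from 3, returning at 10 and from there to 11 by the triflation of step 5: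
- ClC(O)NEt2/K2CO3 in MeCN gives 3-hydroxy-5-methoxy-4-(3-methylbut-2-en-1-yl)phenyl N,N-diethylcarbamate F11. This tertiary carbamate cannot eliminate.
- TIPSCl/imidazole gives 3-methoxy-4-(3-methylbut-2-en-1-yl)-5-(triisopropylsilyloxy)phenyl N,N-diethylcarbamate F12.
- s-BuLi/TMEDA in THF at −78 °C followed by TMSCl (fast, kinetically controlled ortho-lithiation by the stronger director) gives 3-methoxy-4-(3-methylbut-2-en-1-yl)-5-(triisopropylsilyloxy)-2-(trimethylsilyl)phenyl N,N-diethylcarbamate F13.
- Reductive cleavage with Cp2Zr(H)Cl in THF frees phenol 10.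

## Further compounds

F1 | step 9 | 2-[2,4-bis(methoxymethoxy)phenyl]acetic acid | OC(=O)Cc1ccc(OCOC)cc1OCOC
F2 | step 9 | 2-[2,4-bis(methoxymethoxy)phenyl]-1-[2-hydroxy-6-methoxy-5-(3-methylbut-2-en-1-yl)-4-(triisopropylsilyloxy)phenyl]ethan-1-one | COc1c(CC=C(C)C)c(O[Si](C(C)C)(C(C)C)C(C)C)cc(O)c1C(=O)Cc1ccc(OCOC)cc1OCOC
F3 | step 1 | 3-methoxy-5-(triisopropylsilyloxy)phenol | COc1cc(O)cc(O[Si](C(C)C)(C(C)C)C(C)C)c1
F4 | step 1 | triisopropyl[3-methoxy-5-(methoxymethoxy)phenoxy]silane | COCOc1cc(OC)cc(O[Si](C(C)C)(C(C)C)C(C)C)c1
F5 | step 1 | triisopropyl[3-methoxy-5-(methoxymethoxy)-4-(3-methylbut-2-en-1-yl)phenoxy]silane | COCOc1cc(O[Si](C(C)C)(C(C)C)C(C)C)cc(OC)c1CC=C(C)C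
F6 | step 1 | 3-methoxy-5-(methoxymethoxy)-4-(3-methylbut-2-en-1-yl)phenol | COCOc1cc(O)cc(OC)c1CC=C(C)C
F7 | step 1 | 3-methoxy-5-(methoxymethoxy)-4-(3-methylbut-2-en-1-yl)phenyl N-isopropylcarbamate | COCOc1cc(OC(=O)NC(C)C)cc(OC)c1CC=C(C)C
F8 | step 2 | 5-(tert-butyldimethylsilyloxy)-3-methoxy-2-(3-methylbut-2-en-1-yl)phenol | COc1cc(O[Si](C)(C)C(C)(C)C)cc(O)c1CC=C(C)C
F9 | step 2 | tert-butyl[3-methoxy-4-(3-methylbut-2-en-1-yl)-5-(triisopropylsilyloxy)phenoxy]dimethylsilane | COc1cc(O[Si](C)(C)C(C)(C)C)cc(O[Si](C(C)C)(C(C)C)C(C)C)c1CC=C(C)C
F10 | step 2 | 3-methoxy-4-(3-methylbut-2-en-1-yl)-5-(triisopropylsilyloxy)phenol | COc1cc(O)cc(O[Si](C(C)C)(C(C)C)C(C)C)c1CC=C(C)C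
F11 | step 4 | 3-hydroxy-5-methoxy-4-(3-methylbut-2-en-1-yl)phenyl N,N-diethylcarbamate | CCN(CC)C(=O)Oc1cc(O)c(CC=C(C)C)c(OC)c1
F12 | step 4 | 3-methoxy-4-(3-methylbut-2-en-1-yl)-5-(triisopropylsilyloxy)phenyl N,N-diethylcarbamate | CCN(CC)C(=O)Oc1cc(O[Si](C(C)C)(C(C)C)C(C)C)c(CC=C(C)C)c(OC)c1
F13 | step 4 | 3-methoxy-4-(3-methylbut-2-en-1-yl)-5-(triisopropylsilyloxy)-2-(trimethylsilyl)phenyl N,N-diethylcarbamate | CCN(CC)C(=O)Oc1cc(O[Si](C(C)C)(C(C)C)C(C)C)c(CC=C(C)C)c(OC)c1[Si](C)(C)C
A1 | alternative 1 | 5-methoxy-7-(methoxymethoxy)-2,2-dimethyl-6-(3-methylbut-2-en-1-yl)-4H-benzo[d][1,3]dioxin-4-one | COc1c(CC=C(C)C)c(OCOC)cc2OC(C)(C)OC(=O)c12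
A2 | alternative 1 | [2,4-bis(methoxymethoxy)benzyl]triphenylphosphonium bromide | COCOc1ccc(C[P+](c2ccccc2)(c2ccccc2)c2ccccc2)c(OCOC)c1.[Br-]
A3 | alternative 1 | 5-methoxy-7-(methoxymethoxy)-3-[2,4-bis(methoxymethoxy)phenyl]-6-(3-methylbut-2-en-1-yl)-4H-chromen-4-one | COc1c(CC=C(C)C)c(OCOC)cc2occ(-c3ccc(OCOC)cc3OCOC)c(=O)c12
A4 | alternative 2 | 2-{2-[2,4-bis(methoxymethoxy)phenyl]-2-oxoethoxy}-6-methoxy-4-(methoxymethoxy)-5-(3-methylbut-2-en-1-yl)benzaldehyde | COc1c(CC=C(C)C)c(OCOC)cc(OCC(=O)c2ccc(OCOC)cc2OCOC)c1C=O
A5 | alternative 2 | racemic 3-hydroxy-5-methoxy-7-(methoxymethoxy)-3-[2,4-bis(methoxymethoxy)phenyl]-6-(3-methylbut-2-en-1-yl)chroman-4-one | COc1c(CC=C(C)C)c(OCOC)cc2OCC(O)(c3ccc(OCOC)cc3OCOC)C(=O)c12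
A6 | alternative 3 | methyl 5-[2,4-bis(methoxymethoxy)phenyl]-2-methyl-4-oxo-4H-pyran-3-carboxylate | COC(=O)c1c(C)occ(-c2ccc(OCOC)cc2OCOC)c1=O
A7 | alternative 3 | N-methoxy-N,5-dimethylhex-4-enamide | CON(C)C(=O)CCC=C(C)C
A8 | alternative 3 | 5,7-dihydroxy-3-[2,4-bis(methoxymethoxy)phenyl]-6-(3-methylbut-2-en-1-yl)-4H-chromen-4-one | CC(C)=CCc1c(O)cc2occ(-c3ccc(OCOC)cc3OCOC)c(=O)c2c1O
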